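**Plan**

- Retrosynthesis: the three silyl ethers come off last. The lactone carbonyl C-2 is traced back to the O–CH2 group of a 3,6-dihydro-2H-pyran (allylic oxidation). The ring is then cut at C-5–C-6 (cation–olefin closure) and at O-1–C-6 (condensation), giving a tris-silyloxy C16 aldehyde and a 2-silylbut-3-en-1-ol unit.
- The aldehyde chain is cut at both bonds to side-chain C-4′ (C-3′–C-4′ and C-4′–C-5′), a dithiane-masked carbon, giving two terminal epoxides.
- Enabling feature: C-6 is a carbinol carbon bound to ring oxygen O-1, so it can become an oxocarbenium carbon (O-1=C-6). C-5 is allylic to C-3=C-4, so it can be the terminus of an allylsilane with silicon on C-3. Closing C-5 onto C-6 makes the six-membered O-1/C-2–C-6 ring and, by loss of silicon, puts the double bond at C-3=C-4.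
- Forward: two epoxides and a silyl dithiane are joined in one flask; unmasking, anti reduction, silylation and ozonolysis give the aldehyde. The chiral silane is made in parallel. Ring closure, oxidation of the ring CH2 to C=O and desilylation follow.
- Stereochemistry: C-6′ and C-2′ come from (R)-epichlorohydrin (used twice); C-4′ from hydroxyl-directed anti reduction; C-6 from the C–Si stereocentre (asymmetric Si–H insertion) by anti-SE2′ chirality transfer, after which silicon is gone.

Key step: step 15

Remark: unprimed locants refer to the lactone ring of the target, primed locants to its pentadecyl side chain.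

Note: one calibration run settles which Rh2(DOSP)4 enantiomer gives the (2S)-silyl ester in step 12.

**Route**

Step 1
Reactants: 1 (R)-epichlorohydrin; 2 n-octylmagnesium bromide
Product: 3 (2R)-1-chloroundecan-2-ol
Conditions: CuI (10 mol%), THF, −40 → 0 °C; aq. NH4Cl
Reagents that add atoms: none
Why: Copper-catalysed Grignard opening of the terminal epoxide at its CH2 carbon (SN2) leaves the C–O stereocentre untouched, so the carbinol configuration is that of the chiral-pool epoxide.

Step 2
Reactants: 3 (2R)-1-chloroundecan-2-ol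
Product: 4 (2R)-2-nonyloxirane
Conditions: NaOH (powdered), Et2O, rt
Reagents that add atoms: none
Why: Intramolecular Williamson etherification of the chlorohydrin displaces chloride at the primary carbon, so the stereocentre is retained.

Step 3
Reactants: 1 (R)-epichlorohydrin; 5 vinylmagnesium bromide
Product: 6 (2R)-1-chloropent-4-en-2-ol
Conditions: CuI (10 mol%), THF, −40 → 0 °C; aq. NH4Cl
Reagents that add atoms: none
Why: The same copper-catalysed SN2 epoxide opening at CH2 installs the allyl group and keeps the carbinol configuration of the chiral pool.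

Step 4
Reactants: 6 (2R)-1-chloropent-4-en-2-ol
Product: 7 (2R)-2-(prop-2-en-1-yl)oxirane
Conditions: NaOH (powdered), Et2O, rt; distillation
Reagents that add atoms: none
Why: Chlorohydrin ring closure (intramolecular Williamson etherification) at the primary carbon gives the volatile epoxide with the stereocentre retained.

Step 5
Reactants: 8 2-(tert-butyldimethylsilyl)-1,3-dithiane; 4 (2R)-2-nonyloxirane; 7 (2R)-2-(prop-2-en-1-yl)oxirane
Product: 12 (2R)-1-{2-[(2R)-2-(tert-butyldimethylsilyloxy)undecyl]-1,3-dithian-2-yl}pent-4-en-2-ol, via lithiated silyl dithiane 9 (not isolated), via lithium alkoxide adduct 10 (not isolated), via Brook-rearranged lithiodithiane 11 (not isolated)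
Conditions: t-BuLi, Et2O, −78 → −45 °C; 4, −78 → −25 °C; then 7, HMPA/THF, −78 → 0 °C; aq. NH4Cl
Reagents that add atoms: none
Why: Three-component dithiane linchpin coupling: the lithiated silyl dithiane opens 4 at CH2, HMPA triggers a 1,4-Brook rearrangement (silyl shift from carbon to oxygen) that regenerates a dithiane anion, and this opens 7 at CH2; both carbinol centres come unchanged from the epoxides.

Step 6
Reactants: 12 (2R)-1-{2-[(2R)-2-(tert-butyldimethylsilyloxy)undecyl]-1,3-dithian-2-yl}pent-4-en-2-ol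
Product: 13 (4R,8R)-8-(tert-butyldimethylsilyloxy)-4-hydroxyheptadec-1-en-6-one
Conditions: MeI, CaCO3, MeCN/H2O (9:1), 45 °C
Reagents that add atoms: water, O
Why: Dithiane unmasking by S-methylation and hydrolysis releases the ketone under near-neutral conditions that spare the silyl ether, the alkene and the β-hydroxy ketone.

Step 7
Reactants: 13 (4R,8R)-8-(tert-butyldimethylsilyloxy)-4-hydroxyheptadec-1-en-6-one
Product: 14 (4R,6S,8R)-8-(tert-butyldimethylsilyloxy)heptadec-1-ene-4,6-diol
Conditions: Me4NBH(OAc)3, MeCN/AcOH (1:1), −30 °C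
Reagents that add atoms: none
Why: Evans–Saksena reduction: the free 4-hydroxyl binds boron and delivers hydride intramolecularly through a chair transition state, so the new C-6 centre is 1,3-anti to C-4 and thereby syn to the fixed silyloxy centre C-8.

Step 8
Reactants: 14 (4R,6S,8R)-8-(tert-butyldimethylsilyloxy)heptadec-1-ene-4,6-diol
Product: 15 (4R,6R,8R)-4,6,8-tris(tert-butyldimethylsilyloxy)heptadec-1-ene
Conditions: TBSOTf, 2,6-lutidine, CH2Cl2, 0 °C
Reagents that add atoms: tert-butyldimethylsilyl triflate, CC(C)(C)[Si](C)(C)OS(=O)(=O)C(F)(F)F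
Why: Silyl triflate silylation of both secondary hydroxyls gives a uniformly protected, non-chelating triol that tolerates the later Lewis acid and falls in one final operation.

Step 9
Reactants: 15 (4R,6R,8R)-4,6,8-tris(tert-butyldimethylsilyloxy)heptadec-1-ene
Product: 17 (3S,5R,7R)-3,5,7-tris(tert-butyldimethylsilyloxy)hexadecanal, via secondary ozonide 16 (not isolated)
Conditions: O3, CH2Cl2, −78 °C; then PPh3, −78 °C → rt
Reagents that add atoms: ozone, [O-][O+]=O
Why: Ozonolysis with reductive work-up cleaves the terminal vinyl group to the aldehyde without touching silyl ethers or stereocentres; the β-silyloxy aldehyde is used without chromatography to avoid elimination.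

Step 10
Reactants: 18 ethyl diazoacetate; 19 acetaldehyde
Product: 20 ethyl 2-diazo-3-hydroxybutanoate (racemic)
Conditions: DBU (10 mol%), MeCN, 0 °C → rt
Reagents that add atoms: none
Why: Base-catalysed aldol-type addition of the diazoacetate carbanion to the aldehyde gives the β-hydroxy α-diazo ester, whose stereocentre is removed in the next step.

Step 11
Reactants: 20 ethyl 2-diazo-3-hydroxybutanoate
Product: 21 ethyl 2-diazobut-3-enoate
Conditions: POCl3, Et3N, CH2Cl2, 0 °C
Reagents that add atoms: none
Why: Dehydration through the dichlorophosphate (E2-type elimination) gives the vinyldiazoacetate, which is used at once because it slowly closes to a pyrazole.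

Step 12
Reactants: 21 ethyl 2-diazobut-3-enoate
Product: 22 ethyl (2S)-2-[dimethyl(phenyl)silyl]but-3-enoate
Conditions: PhMe2SiH (1.5 equiv), Rh2(DOSP)4 (1 mol%, enantiomer as required for the 2S ester), pentane, −78 °C, slow addition of 21
Reagents that add atoms: dimethylphenylsilane, C[SiH](C)c1ccccc1
Why: Catalytic asymmetric carbenoid Si–H insertion takes place at the carbenoid carbon, not the vinylogous terminus, and the chiral dirhodium carboxylate differentiates the carbene faces to set the C–Si stereocentre of the α-silyl β,γ-unsaturated ester.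

Step 13
Reactants: 22 ethyl (2S)-2-[dimethyl(phenyl)silyl]but-3-enoate
Product: 23 (2S)-2-[dimethyl(phenyl)silyl]but-3-en-1-ol
Conditions: i-Bu2AlH (2.2 equiv), CH2Cl2, −78 °C; aq. potassium sodium tartrate
Reagents that add atoms: none
Why: Hydride reduction of the ester at low temperature leaves the C–Si centre and the allylsilane untouched, and the aluminium alkoxide does not undergo Peterson elimination.

Step 14
Reactants: 23 (2S)-2-[dimethyl(phenyl)silyl]but-3-en-1-ol
Product: 24 {[(2S)-2-[dimethyl(phenyl)silyl]but-3-en-1-yl]oxy}trimethylsilane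
Conditions: TMSCl, Et3N, CH2Cl2, 0 °C
Reagents that add atoms: trimethylsilyl chloride, C[Si](C)(C)Cl
Why: O-Silylation gives the silyl ether needed for aprotic, silyl-triflate-catalysed condensation with the aldehyde.

Step 15
Reactants: 17 (3S,5R,7R)-3,5,7-tris(tert-butyldimethylsilyloxy)hexadecanal; 24 {[(2S)-2-[dimethyl(phenyl)silyl]but-3-en-1-yl]oxy}trimethylsilane
Product: 26 (2S)-2-[(2R,4R,6R)-2,4,6-tris(tert-butyldimethylsilyloxy)pentadecyl]-3,6-dihydro-2H-pyran, via oxocarbenium triflate 25 (not isolated)
Conditions: TMSOTf (0.3 equiv), 2,6-di-tert-butyl-4-methylpyridine (0.1 equiv), CH2Cl2, −78 °C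
Reagents that add atoms: none
Why: The silyl triflate condenses aldehyde 17 with silyl ether 24 to the (E)-oxocarbenium ion 25 (ring O–C bond), whose carbon is attacked by the terminal vinyl carbon of the allylsilane; the β-silyl carbocation then loses silicon and leaves the ring double bond next to the O–CH2 group. The closest known reaction type is the silyl-Prins (intramolecular Hosomi–Sakurai) annulation of β-hydroxy allylsilanes with aldehydes to 3,6-dihydro-2H-pyrans. The dihydropyran ring closes in a 6-endo-trig cation–olefin mode through a chair-like transition state, and the bond made (C-2–C-3 of 26) is the future C-5–C-6 bond of the lactone. The new stereocentre C-2 is controlled by the C–Si stereocentre alone: the C–Si bond must lie axial and anti to the incoming oxocarbenium carbon (anti-SE2′) while the side chain of the (E)-oxocarbenium ion sits equatorial, which places chain and silicon cis and turns the (S)-silane into (2S); any minor antipode of 24 ends up as a separable C-2 epimer. The step needs C–C closure to outrun intermolecular allylation of free aldehyde, 2-oxonia-Cope exchange, Peterson-type loss of silicon and β-elimination of the silyloxy aldehyde; this is secured by the β-silicon effect, which makes closure fast at −78 °C, by feeding the alcohol as its silyl ether so that mixed-acetal formation precedes C-allylation, and by the hindered pyridine, which removes protic acid.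

Step 16
Reactants: 26 (2S)-2-[(2R,4R,6R)-2,4,6-tris(tert-butyldimethylsilyloxy)pentadecyl]-3,6-dihydro-2H-pyran
Product: 27 (6S)-6-[(2R,4R,6R)-2,4,6-tris(tert-butyldimethylsilyloxy)pentadecyl]-5,6-dihydro-2H-pyran-2-one
Conditions: [C5H5NH][CrO3Cl] (pyridinium chlorochromate, 4 equiv), NaOAc, 4 Å MS, CH2Cl2, 40 °C
Reagents that add atoms: pyridinium chlorochromate [C5H5NH][CrO3Cl], [O-][Cr](=O)(=O)Cl.c1cc[nH+]cc1
Why: Allylic oxidation by hexavalent chromium attacks the ring CH2 that is both allylic and bound to oxygen (C-6 of 26), converting the cyclic allyl ether into the α,β-unsaturated δ-lactone without moving the double bond or touching the stereocentres.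

Step 17
Reactants: 27 (6S)-6-[(2R,4R,6R)-2,4,6-tris(tert-butyldimethylsilyloxy)pentadecyl]-5,6-dihydro-2H-pyran-2-one
Product: 28 (6S)-6-[(2S,4R,6R)-2,4,6-trihydroxypentadecyl]-5,6-dihydro-2H-pyran-2-one
Conditions: HF (48% aq.), MeCN, 0 °C → rt
Reagents that add atoms: none
Why: Fluoride-driven desilylation under mildly acidic conditions frees the three hydroxyls while the base-sensitive unsaturated lactone (prone to oxa-Michael closure by the 2′-hydroxyl) stays intact.

**Compound list**

1 | (R)-epichlorohydrin, (2R)-2-(chloromethyl)oxirane | ClC[C@H]1CO1 | starting material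
2 | n-octylmagnesium bromide | CCCCCCCC[Mg]Br | starting material
3 | (2R)-1-chloroundecan-2-ol | CCCCCCCCC[C@@H](O)CCl | intermediate
4 | (2R)-2-nonyloxirane | CCCCCCCCC[C@@H]1CO1 | intermediate
5 | vinylmagnesium bromide | C=C[Mg]Br | starting material
6 | (2R)-1-chloropent-4-en-2-ol | C=CC[C@@H](O)CCl | intermediate
7 | (2R)-2-(prop-2-en-1-yl)oxirane | C=CC[C@@H]1CO1 | intermediate
8 | 2-(tert-butyldimethylsilyl)-1,3-dithiane | CC(C)(C)[Si](C)(C)C1SCCCS1 | starting material
9 | 2-lithio-2-(tert-butyldimethylsilyl)-1,3-dithiane | [Li]C1([Si](C)(C)C(C)(C)C)SCCCS1 | intermediate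
10 | lithium (2R)-1-[2-(tert-butyldimethylsilyl)-1,3-dithian-2-yl]undecan-2-olate | CCCCCCCCC[C@@H](O[Li])CC1([Si](C)(C)C(C)(C)C)SCCCS1 | intermediate
11 | 2-lithio-2-[(2R)-2-(tert-butyldimethylsilyloxy)undecyl]-1,3-dithiane | CCCCCCCCC[C@@H](O[Si](C)(C)C(C)(C)C)CC1([Li])SCCCS1 | intermediate
12 | (2R)-1-{2-[(2R)-2-(tert-butyldimethylsilyloxy)undecyl]-1,3-dithian-2-yl}pent-4-en-2-ol | CCCCCCCCC[C@@H](O[Si](C)(C)C(C)(C)C)CC1(SCCCS1)C[C@H](O)CC=C | intermediate
13 | (4R,8R)-8-(tert-butyldimethylsilyloxy)-4-hydroxyheptadec-1-en-6-one | CCCCCCCCC[C@@H](O[Si](C)(C)C(C)(C)C)CC(=O)C[C@H](O)CC=C | intermediate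
14 | (4R,6S,8R)-8-(tert-butyldimethylsilyloxy)heptadec-1-ene-4,6-diol | CCCCCCCCC[C@@H](O[Si](C)(C)C(C)(C)C)C[C@@H](O)C[C@H](O)CC=C | intermediate
15 | (4R,6R,8R)-4,6,8-tris(tert-butyldimethylsilyloxy)heptadec-1-ene | CCCCCCCCC[C@@H](O[Si](C)(C)C(C)(C)C)C[C@@H](O[Si](C)(C)C(C)(C)C)C[C@H](O[Si](C)(C)C(C)(C)C)CC=C | intermediate
16 | 3-[(2S,4R,6R)-2,4,6-tris(tert-butyldimethylsilyloxy)pentadecyl]-1,2,4-trioxolane (secondary ozonide, both ring epimers) | CCCCCCCCC[C@@H](O[Si](C)(C)C(C)(C)C)C[C@@H](O[Si](C)(C)C(C)(C)C)C[C@H](O[Si](C)(C)C(C)(C)C)CC1OCOO1 | intermediate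
17 | (3S,5R,7R)-3,5,7-tris(tert-butyldimethylsilyloxy)hexadecanal | CCCCCCCCC[C@@H](O[Si](C)(C)C(C)(C)C)C[C@@H](O[Si](C)(C)C(C)(C)C)C[C@H](O[Si](C)(C)C(C)(C)C)CC=O | intermediate
18 | ethyl diazoacetate | CCOC(=O)C=[N+]=[N-] | starting material
19 | acetaldehyde | CC=O | starting material
20 | ethyl 2-diazo-3-hydroxybutanoate (racemic) | CCOC(=O)C(=[N+]=[N-])C(C)O | intermediate
21 | ethyl 2-diazobut-3-enoate | CCOC(=O)C(=[N+]=[N-])C=C | intermediate
22 | ethyl (2S)-2-[dimethyl(phenyl)silyl]but-3-enoate | C=C[C@H]([Si](C)(C)c1ccccc1)C(=O)OCC | intermediate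
23 | (2S)-2-[dimethyl(phenyl)silyl]but-3-en-1-ol | C=C[C@H]([Si](C)(C)c1ccccc1)CO | intermediate
24 | {[(2S)-2-[dimethyl(phenyl)silyl]but-3-en-1-yl]oxy}trimethylsilane | C=C[C@H]([Si](C)(C)c1ccccc1)CO[Si](C)(C)C | intermediate
25 | (E)-oxocarbenium triflate from 17 and 24: O-[(2S)-2-[dimethyl(phenyl)silyl]but-3-en-1-yl] oxonium of aldehyde 17 | CCCCCCCCC[C@@H](O[Si](C)(C)C(C)(C)C)C[C@@H](O[Si](C)(C)C(C)(C)C)C[C@H](O[Si](C)(C)C(C)(C)C)C/C=[O+]/C[C@@H]([Si](C)(C)c1ccccc1)C=C.[O-]S(=O)(=O)C(F)(F)F | intermediate
26 | (2S)-2-[(2R,4R,6R)-2,4,6-tris(tert-butyldimethylsilyloxy)pentadecyl]-3,6-dihydro-2H-pyran | CCCCCCCCC[C@@H](O[Si](C)(C)C(C)(C)C)C[C@@H](O[Si](C)(C)C(C)(C)C)C[C@H](O[Si](C)(C)C(C)(C)C)C[C@@H]1CC=CCO1 | intermediate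
27 | (6S)-6-[(2R,4R,6R)-2,4,6-tris(tert-butyldimethylsilyloxy)pentadecyl]-5,6-dihydro-2H-pyran-2-one | CCCCCCCCC[C@@H](O[Si](C)(C)C(C)(C)C)C[C@@H](O[Si](C)(C)C(C)(C)C)C[C@H](O[Si](C)(C)C(C)(C)C)C[C@@H]1CC=CC(=O)O1 | intermediate
28 | (6S)-6-[(2S,4R,6R)-2,4,6-trihydroxypentadecyl]-5,6-dihydro-2H-pyran-2-one | CCCCCCCCC[C@@H](O)C[C@@H](O)C[C@H](O)C[C@@H]1CC=CC(=O)O1 | target

**Step count and risks**

Total steps: 17. Longest linear sequence: 10 steps (1, 2, 5, 6, 7, 8, 9, 15, 16, 17).

Steps most likely to fail:

1. Step 15 (key step). What may go wrong: incomplete transfer of chirality from silicon (syn-SE2′ leakage or 2-oxonia-Cope exchange before closure), intermolecular allylation of the aldehyde, or β-elimination of the silyloxy aldehyde under the Lewis acid. Fallback: setting out from aldehyde 17, a catalyst-controlled, endo-selective hetero-Diels–Alder reaction with (E)-1-methoxybuta-1,3-diene should give the methyl acetal (2S)-6-methoxy-2-[(2R,4R,6R)-2,4,6-tris(tert-butyldimethylsilyloxy)pentadecyl]-3,6-dihydro-2H-pyran F1. The catalyst is the chromium chloride complex [Cr(L)Cl] (trivalent chromium; L = the tridentate Schiff-base dianion from 3-(1-adamantyl)-2-hydroxy-5-methylbenzaldehyde and cis-1-aminoindan-2-ol, antipode chosen for the S ring centre), with 4 Å molecular sieves, no solvent, rt. Mild hydrolysis (PPTS, acetone/H2O) should give the lactol (6S)-6-[(2R,4R,6R)-2,4,6-tris(tert-butyldimethylsilyloxy)pentadecyl]-5,6-dihydro-2H-pyran-2-ol F2, and MnO2 (CH2Cl2, rt) should oxidise this allylic lactol to lactone 27, where the route is rejoined.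

2. Step 12. What may go wrong: poor facial selectivity with the unsubstituted vinylcarbenoid, or electrocyclisation of 21 to a pyrazole before insertion. Fallback: setting out from 21, Si–H insertion with PhMe2SiH catalysed by Rh2(OAc)4 (CH2Cl2, rt, slow addition) should give racemic ethyl 2-[dimethyl(phenyl)silyl]but-3-enoate F3. Reduction with i-Bu2AlH should give racemic 2-[dimethyl(phenyl)silyl]but-3-en-1-ol F4. Lipase-mediated kinetic resolution (Burkholderia cepacia lipase, vinyl acetate, t-BuOMe, rt; sense to be confirmed on small scale) is expected to acylate the (R)-alcohol to (2R)-2-[dimethyl(phenyl)silyl]but-3-en-1-yl acetate F5 and leave the (S)-alcohol 23, where the route is rejoined.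

3. Step 16. What may go wrong: incomplete conversion, competing oxidation at the other allylic CH2 (C-3 of 26), or acid-induced loss of silyl ethers. Fallback: setting out from 26, a radical C–H peroxidation (t-BuOOH, Rh2(cap)4 = dirhodium tetrakis(caprolactamate), 1 mol%, CH2Cl2, rt) should give the allylic peroxy acetal (2S)-6-(tert-butylperoxy)-2-[(2R,4R,6R)-2,4,6-tris(tert-butyldimethylsilyloxy)pentadecyl]-3,6-dihydro-2H-pyran F6. Kornblum–DeLaMare fragmentation (Et3N, CH2Cl2, rt) should then convert it into lactone 27, where the route is rejoined.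

Further compounds
F1 | step 15 | (2S)-6-methoxy-2-[(2R,4R,6R)-2,4,6-tris(tert-butyldimethylsilyloxy)pentadecyl]-3,6-dihydro-2H-pyran | CCCCCCCCC[C@@H](O[Si](C)(C)C(C)(C)C)C[C@@H](O[Si](C)(C)C(C)(C)C)C[C@H](O[Si](C)(C)C(C)(C)C)C[C@@H]1CC=CC(OC)O1
F2 | step 15 | (6S)-6-[(2R,4R,6R)-2,4,6-tris(tert-butyldimethylsilyloxy)pentadecyl]-5,6-dihydro-2H-pyran-2-ol | CCCCCCCCC[C@@H](O[Si](C)(C)C(C)(C)C)C[C@@H](O[Si](C)(C)C(C)(C)C)C[C@H](O[Si](C)(C)C(C)(C)C)C[C@@H]1CC=CC(O)O1
F3 | step 12 | ethyl 2-[dimethyl(phenyl)silyl]but-3-enoate (racemic) | C=CC([Si](C)(C)c1ccccc1)C(=O)OCC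
F4 | step 12 | 2-[dimethyl(phenyl)silyl]but-3-en-1-ol (racemic) | C=CC([Si](C)(C)c1ccccc1)CO
F5 | step 12 | (2R)-2-[dimethyl(phenyl)silyl]but-3-en-1-yl acetate | C=C[C@@H]([Si](C)(C)c1ccccc1)COC(C)=O
F6 | step 16 | (2S)-6-(tert-butylperoxy)-2-[(2R,4R,6R)-2,4,6-tris(tert-butyldimethylsilyloxy)pentadecyl]-3,6-dihydro-2H-pyran | CCCCCCCCC[C@@H](O[Si](C)(C)C(C)(C)C)C[C@@H](O[Si](C)(C)C(C)(C)C)C[C@H](O[Si](C)(C)C(C)(C)C)C[C@@H]1CC=CC(OOC(C)(C)C)O1
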